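**Retrosynthetic overview**
1. Side chain: the C12–C13 bond comes from a B-alkyl Suzuki coupling of a C9 vinyl group (C11=C12, made from the C11 ester) with the (E)-enol triflate of methyl acetoacetate, which fixes the 13E geometry.
2. Ring B decoration: 6-OH and H5 come from hydroboration of a 5,7-diene; the 7-ene and H9 come from deconjugative protonation of the C11 ester of a 5,8-diene.
3. Key disconnection, C7–C8 and C9–C10: an intramolecular Diels–Alder reaction of the but-2-ynoate of the C18 alcohol with the ring A diene C10=C5–C6=C7. It rests on the C18 oxygen (on C4) and the C9–C10 bond being 1,3-cis on ring A, with C11 on C9, so an O18–C11 ester can carry C8≡C9 to the quaternary C10.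
4. Ring order: ring A is bought as methyl 2-oxocyclohexane-1-carboxylate (C4 set by auxiliary-controlled methylation, then C10 methyl, enol triflate, vinyl); ring B and the seven-membered O18–C11 lactone close together in the key step, and the lactone is then opened.

Key step: step 8

Numbering: labdane numbering is used in all names (ring A = C1–C5, C10; ring B = C5–C10; C11 on C9; C17 on C8; C18 = oxygenated carbon and C19 = methyl on C4; C20 on C10). In all bicyclic compounds C19 and C20 are cis; the SMILES strings carry the absolute configuration.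

Assumption: with the D-valine tert-butyl ester enamine and HMPA as lithium ligand, methylation is taken to give the (S)-ester; the facial sense of this auxiliary depends on the lithium ligand, so the rotation of 6 is checked and L-valine tert-butyl ester is used under the same conditions if the antipode is found.

Step 1
Reactants: 1 methyl 2-oxocyclohexane-1-carboxylate; 2 tert-butyl D-valinate
Product: 3 methyl 2-{[(2R)-1-tert-butoxy-3-methyl-1-oxobutan-2-yl]amino}cyclohex-1-ene-1-carboxylate
Conditions: TsOH·H2O (2 mol %), toluene, reflux, Dean–Stark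
Reagents that add atoms: none
Why: Condensation of the ketone of a β-keto ester with a primary amine (enamine formation) should give the hydrogen-bonded enamino ester; no ring stereocentre is formed.

Step 2
Reactants: 3 enamino ester
Product: 6 methyl (S)-1-methyl-2-oxocyclohexane-1-carboxylate, via lithio-enamine 4 (not isolated), via methylated ketimine 5 (not isolated)
Conditions: LiN(iPr)2, toluene, −78 °C; HMPA (1 equiv); MeI, −78 °C; then 10% aq citric acid, rt
Reagents that add atoms: iodomethane CI; water O
Why: Auxiliary-controlled alkylation of a chelated lithio-enamine (asymmetric enamine alkylation): lithium is held by the nitrogen and both ester carbonyls, the auxiliary directs MeI to one face, which sets C4, and hydrolysis releases the auxiliary.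

Step 3
Reactants: 6 methyl (S)-1-methyl-2-oxocyclohexane-1-carboxylate
Product: 8 methyl (1S)-1,3-dimethyl-2-oxocyclohexane-1-carboxylate (both C3 epimers), via lithium enolate 7 (not isolated)
Conditions: LiN(iPr)2, THF, −78 °C; MeI, −78 → 0 °C
Reagents that add atoms: iodomethane CI
Why: Enolate alkylation at the only enolisable position (the future C10); the new centre may form as a mixture because it becomes sp2 in step 4.

Step 4
Reactants: 8 methyl (1S)-1,3-dimethyl-2-oxocyclohexane-1-carboxylate
Product: 10 methyl (S)-1,3-dimethyl-2-{[(trifluoromethyl)sulfonyl]oxy}cyclohex-2-ene-1-carboxylate, via potassium enolate 9 (not isolated)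
Conditions: KN(SiMe3)2, THF, −78 → 0 °C; PhNTf2, 0 °C → rt
Reagents that add atoms: N-phenylbis(trifluoromethanesulfonimide) O=S(=O)(N(c1ccccc1)S(=O)(=O)C(F)(F)F)C(F)(F)F
Why: O-Sulfonylation of the enolate (enol triflate formation); C4 is quaternary, so only the tetrasubstituted C5=C10 enolate can form.

Step 5
Reactants: 10 enol triflate; 11 tributyl(vinyl)stannane
Product: 12 methyl (S)-1,3-dimethyl-2-vinylcyclohex-2-ene-1-carboxylate
Conditions: Pd(PPh3)4 (5 mol %), LiCl (3 equiv), THF, 65 °C
Reagents that add atoms: none
Why: Stille coupling of an enol triflate with a vinylstannane under zerovalent palladium catalysis, a coupling that tolerates 2,6,6-trisubstituted cyclohexenyl triflates, and C4 is not touched.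

Step 6
Reactants: 12 diene ester
Product: 13 [(1S)-1,3-dimethyl-2-vinylcyclohex-2-en-1-yl]methanol
Conditions: iBu2AlH (2.5 equiv), CH2Cl2, −78 → 0 °C; aq Rochelle salt
Reagents that add atoms: none
Why: Hydride reduction of the ester to the primary alcohol (C18–OH); the diene is inert to the aluminium hydride.

Step 7
Reactants: 13 diene alcohol; 14 but-2-ynoic acid
Product: 15 [(1S)-1,3-dimethyl-2-vinylcyclohex-2-en-1-yl]methyl but-2-ynoate
Conditions: DCC, DMAP (10 mol %), CH2Cl2, 0 °C → rt
Reagents that add atoms: none
Why: Steglich esterification of a primary alcohol; low temperature and catalytic DMAP limit amine addition to the ynoate.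

Step 8
Reactants: 15 [(1S)-1,3-dimethyl-2-vinylcyclohex-2-en-1-yl]methyl but-2-ynoate
Product: 16 12,13,14,15,16-pentanorlabda-5,8-dien-11-oic acid 18,11-lactone (tricyclic; C19 and C20 methyls cis)
Conditions: toluene (0.01 M), BHT (cat.), degassed, sealed tube, 170 °C
Reagents that add atoms: none
Why: Proposed new method: a concerted thermal [4+2] cycloaddition in which the ester-activated alkyne C8≡C9 adds across the ring A diene C10=C5–C6=C7; the closest known reactions are ester-tethered intramolecular Diels–Alder reactions of alkynoates, bridged intramolecular cycloadditions whose tether sits on an inner diene carbon and which give bridgehead dienes, and the intermolecular addition of acetylenic esters to 1-vinyl-2,6,6-trimethylcyclohexene. Ring B closes as a six-membered cyclohexa-1,4-diene (C5=C6, C8=C9) by the cycloaddition itself, and the seven-membered lactone closes in bridged mode because the three-atom C18–O–C11 chain ties C4 to C9 across C5–C10. The new stereocentre C10 is controlled by C4: the short tether can bring C9 to C10 only on the ring A face that carries C18, so C9 ends cis to C18 and C20 cis to C19. The regiochemistry (carbonyl carbon C11 on C9, methyl C17 on C8) is fixed by the tether, the opposite orientation being out of reach. The step needs the cycloaddition to outrun the [1,5]-hydrogen shift from C20 to C7 that is open to this diene (hence the cap near 170 °C), the ester must fold into its less favoured cisoid rotamer, and high dilution with BHT holds back intermolecular addition and polymerisation.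

Step 9
Reactants: 16 tricyclic lactone
Product: 17 methyl 18-hydroxy-12,13,14,15,16-pentanorlabda-5,8-dien-11-oate
Conditions: K2CO3 (0.2 equiv), MeOH, 0 °C → rt; aq NH4Cl before concentration
Reagents that add atoms: methanol CO
Why: Transesterification (methanolysis) of the bridged lactone should be driven by release of the bridgehead-diene strain, and mild base at low temperature leaves the doubly allylic C7 hydrogens alone.

Step 10
Reactants: 17 hydroxy ester
Product: 18 methyl 18-(tert-butyldimethylsilyloxy)-12,13,14,15,16-pentanorlabda-5,8-dien-11-oate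
Conditions: TBSCl, imidazole, DMF, rt
Reagents that add atoms: tert-butyldimethylsilyl chloride CC(C)(C)[Si](C)(C)Cl
Why: Silylation of the primary C18 alcohol removes the only acidic OH before the enolate chemistry.

Step 11
Reactants: 18 silyl ether ester
Product: 20 methyl 18-(tert-butyldimethylsilyloxy)-12,13,14,15,16-pentanorlabda-5,7-dien-11-oate (H9 trans to C20), via lithium trienolate 19 (not isolated)
Conditions: LiN(iPr)2 (1.5 equiv), DMPU, THF, −78 → −40 °C; inverse quench into AcOH/THF, −78 °C
Reagents that add atoms: none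
Why: Deconjugative protonation of an extended ester enolate: the doubly allylic C7–H (also γ to the ester) is the most acidic hydrogen and should be removed in preference to the C17 methyl hydrogens, and kinetic protonation of the trienolate at its α-carbon C9 on the face away from the C20 methyl sets H9 trans to C20.

Step 12
Reactants: 20 5,7-diene ester
Product: 22 methyl 6-hydroxy-18-(tert-butyldimethylsilyloxy)-12,13,14,15,16-pentanorlabd-7-en-11-oate (H5/6-OH cis; trans to C20), via C6 alkylborane 21 (not isolated)
Conditions: BH3·THF (1.2 equiv), THF, 0 °C; then 30% H2O2, aq NaOAc, 0 °C → rt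
Reagents that add atoms: hydrogen peroxide OO
Why: Hydroboration–oxidation of a ring B 5,7-diene at C5=C6, the behaviour known for steroidal 5,7-dienes: syn addition of H to C5 and boron to C6 on the face opposite the C19 and C20 methyls gives the trans ring fusion and the 6-OH cis to H5, whereas attack on C7=C8 would push C17 against C20.

Step 13
Reactants: 22 6-hydroxy ester
Product: 23 methyl 6,18-bis(tert-butyldimethylsilyloxy)-12,13,14,15,16-pentanorlabd-7-en-11-oate
Conditions: TBSOTf, 2,6-lutidine, CH2Cl2, −78 → 0 °C
Reagents that add atoms: tert-butyldimethylsilyl trifluoromethanesulfonate CC(C)(C)[Si](C)(C)OS(=O)(=O)C(F)(F)F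
Why: Silylation of the hindered secondary allylic alcohol with the silyl triflate protects O6 for the redox steps.

Step 14
Reactants: 23 bis-silyl ether ester
Product: 24 6,18-bis(tert-butyldimethylsilyloxy)-12,13,14,15,16-pentanorlabd-7-en-11-ol
Conditions: iBu2AlH (2.5 equiv), CH2Cl2, −78 → 0 °C; aq Rochelle salt
Reagents that add atoms: none
Why: Ester reduction by a non-basic hydride leaves C9 and both silyl ethers intact.

Step 15
Reactants: 24 C11 alcohol
Product: 25 6,18-bis(tert-butyldimethylsilyloxy)-12,13,14,15,16-pentanorlabd-7-en-11-al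
Conditions: DMP, CH2Cl2, 0 °C → rt; used at once
Reagents that add atoms: none
Why: Dess–Martin oxidation under near-neutral conditions should give the β,γ-unsaturated aldehyde without epimerisation at C9 or migration of the alkene.

Step 16
Reactants: 25 C11 aldehyde
Product: 26 6,18-bis(tert-butyldimethylsilyloxy)-13,14,15,16-tetranorlabda-7,11-diene
Conditions: Ph3PCH3Br, KN(SiMe3)2, THF, 0 °C; then 25, −78 → 0 °C
Reagents that add atoms: methyltriphenylphosphonium bromide C[P+](c1ccccc1)(c1ccccc1)c1ccccc1.[Br-]
Why: Wittig methylenation; at −78 °C the unstabilised ylide should add to the aldehyde faster than it deprotonates C9.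

Step 17
Reactants: 27 methyl acetoacetate
Product: 28 methyl (E)-3-{[(trifluoromethyl)sulfonyl]oxy}but-2-enoate
Conditions: Tf2O, 25% aq Me4NOH, hexanes, 5 °C
Reagents that add atoms: trifluoromethanesulfonic anhydride O=S(=O)(OS(=O)(=O)C(F)(F)F)C(F)(F)F
Why: Biphasic O-triflation of the acetoacetate enolate; the non-chelating tetramethylammonium counter-ion should give the (E)-enol triflate (OTf trans to the ester), whereas a lithium base would give the Z isomer.

Step 18
Reactants: 26 C9 vinyl compound; 28 (E)-enol triflate
Product: 30 methyl (13E)-6,18-bis(tert-butyldimethylsilyloxy)labda-7,13-dien-15-oate, via B-alkyl-9-BBN adduct 29 (not isolated)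
Conditions: 9-BBN dimer, THF, rt → 40 °C; then 28, PdCl2(dppf) (5 mol %), K3PO4 (3 M aq), DMF, rt
Reagents that add atoms: none
Why: Anti-Markovnikov hydroboration of the monosubstituted alkene by 9-BBN (the trisubstituted C7=C8 bond does not react) followed by B-alkyl Suzuki–Miyaura coupling with the divalent palladium precatalyst, which proceeds with retention at C13 and so gives the 13E-enoate.

Step 19
Reactants: 30 bis-silyl ether of the target
Product: 31 methyl (4S,5S,6R,9R,10S,13E)-6,18-dihydroxylabda-7,13-dien-15-oate (CNP0149445.1)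
Conditions: Bu4NF (4 equiv), THF, rt
Reagents that add atoms: none
Why: Fluoride-induced cleavage of both silyl ethers (desilylation) should release the diol without touching the methyl enoate.

**Compound list**
1 | methyl 2-oxocyclohexane-1-carboxylate | COC(=O)C1CCCCC1=O | starting material
2 | tert-butyl D-valinate | CC(C)[C@@H](N)C(=O)OC(C)(C)C | starting material
3 | methyl 2-{[(2R)-1-tert-butoxy-3-methyl-1-oxobutan-2-yl]amino}cyclohex-1-ene-1-carboxylate | COC(=O)C1=C(N[C@H](C(C)C)C(=O)OC(C)(C)C)CCCC1 | intermediate
4 | lithio-enamine of 3 (N-lithiated) | COC(=O)C1=C([N-][C@H](C(C)C)C(=O)OC(C)(C)C)CCCC1.[Li+] | intermediate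
5 | methyl (1S)-1-methyl-2-{[(2R)-1-tert-butoxy-3-methyl-1-oxobutan-2-yl]imino}cyclohexane-1-carboxylate | COC(=O)[C@@]1(C)CCCCC1=N[C@H](C(C)C)C(=O)OC(C)(C)C | intermediate
6 | methyl (S)-1-methyl-2-oxocyclohexane-1-carboxylate | COC(=O)[C@@]1(C)CCCCC1=O | intermediate
7 | lithium enolate of 6 (toward the future C10) | COC(=O)[C@@]1(C)CCCC=C1[O-].[Li+] | intermediate
8 | methyl (1S)-1,3-dimethyl-2-oxocyclohexane-1-carboxylate, both C3 epimers | COC(=O)[C@@]1(C)CCCC(C)C1=O | intermediate
9 | potassium enolate of 8 | COC(=O)[C@@]1(C)CCCC(C)=C1[O-].[K+] | intermediate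
10 | methyl (S)-1,3-dimethyl-2-{[(trifluoromethyl)sulfonyl]oxy}cyclohex-2-ene-1-carboxylate | COC(=O)[C@@]1(C)CCCC(C)=C1OS(=O)(=O)C(F)(F)F | intermediate
11 | tributyl(vinyl)stannane | C=C[Sn](CCCC)(CCCC)CCCC | starting material
12 | methyl (S)-1,3-dimethyl-2-vinylcyclohex-2-ene-1-carboxylate | COC(=O)[C@@]1(C)CCCC(C)=C1C=C | intermediate
13 | [(1S)-1,3-dimethyl-2-vinylcyclohex-2-en-1-yl]methanol | OC[C@@]1(C)CCCC(C)=C1C=C | intermediate
14 | but-2-ynoic acid | CC#CC(=O)O | starting material
15 | [(1S)-1,3-dimethyl-2-vinylcyclohex-2-en-1-yl]methyl but-2-ynoate | CC#CC(=O)OC[C@@]1(C)CCCC(C)=C1C=C | intermediate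
16 | tricyclic lactone: 5,8-diene with C17 methyl on C8, C11 carbonyl on C9 esterified by O18 (seven-membered ring), C19 and C20 cis | CC1=C2C(=O)OC[C@@]3(C)CCC[C@]2(C)C3=CC1 | intermediate
17 | methyl 18-hydroxy-12,13,14,15,16-pentanorlabda-5,8-dien-11-oate (C19/C20 cis) | COC(=O)C1=C(C)CC=C2[C@@](C)(CO)CCC[C@@]12C | intermediate
18 | methyl 18-(tert-butyldimethylsilyloxy)-12,13,14,15,16-pentanorlabda-5,8-dien-11-oate | COC(=O)C1=C(C)CC=C2[C@@](C)(CO[Si](C)(C)C(C)(C)C)CCC[C@@]12C | intermediate
19 | lithium trienolate of 18 (C5=C6–C7=C8–C9=C11) | COC([O-])=C1C(C)=CC=C2[C@@](C)(CO[Si](C)(C)C(C)(C)C)CCC[C@@]12C.[Li+] | intermediate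
20 | methyl 18-(tert-butyldimethylsilyloxy)-12,13,14,15,16-pentanorlabda-5,7-dien-11-oate, H9 trans to C20 | COC(=O)[C@@H]1C(C)=CC=C2[C@@](C)(CO[Si](C)(C)C(C)(C)C)CCC[C@@]12C | intermediate
21 | C6 alkylborane from 20 (boron and H5 cis, both trans to C20) | COC(=O)[C@@H]1C(C)=C[C@@H](B)[C@@H]2[C@@](C)(CO[Si](C)(C)C(C)(C)C)CCC[C@@]12C | intermediate
22 | methyl 6-hydroxy-18-(tert-butyldimethylsilyloxy)-12,13,14,15,16-pentanorlabd-7-en-11-oate (H5, H9 and 6-OH trans to C20) | COC(=O)[C@@H]1C(C)=C[C@@H](O)[C@@H]2[C@@](C)(CO[Si](C)(C)C(C)(C)C)CCC[C@@]12C | intermediate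
23 | methyl 6,18-bis(tert-butyldimethylsilyloxy)-12,13,14,15,16-pentanorlabd-7-en-11-oate | COC(=O)[C@@H]1C(C)=C[C@@H](O[Si](C)(C)C(C)(C)C)[C@@H]2[C@@](C)(CO[Si](C)(C)C(C)(C)C)CCC[C@@]12C | intermediate
24 | 6,18-bis(tert-butyldimethylsilyloxy)-12,13,14,15,16-pentanorlabd-7-en-11-ol | OC[C@@H]1C(C)=C[C@@H](O[Si](C)(C)C(C)(C)C)[C@@H]2[C@@](C)(CO[Si](C)(C)C(C)(C)C)CCC[C@@]12C | intermediate
25 | 6,18-bis(tert-butyldimethylsilyloxy)-12,13,14,15,16-pentanorlabd-7-en-11-al | O=C[C@@H]1C(C)=C[C@@H](O[Si](C)(C)C(C)(C)C)[C@@H]2[C@@](C)(CO[Si](C)(C)C(C)(C)C)CCC[C@@]12C | intermediate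
26 | 6,18-bis(tert-butyldimethylsilyloxy)-13,14,15,16-tetranorlabda-7,11-diene (C9 vinyl compound) | C=C[C@@H]1C(C)=C[C@@H](O[Si](C)(C)C(C)(C)C)[C@@H]2[C@@](C)(CO[Si](C)(C)C(C)(C)C)CCC[C@@]12C | intermediate
27 | methyl acetoacetate | COC(=O)CC(C)=O | starting material
28 | methyl (E)-3-{[(trifluoromethyl)sulfonyl]oxy}but-2-enoate | COC(=O)/C=C(\C)OS(=O)(=O)C(F)(F)F | intermediate
29 | B-alkyl-9-BBN adduct of 26 (boron on C12) | C1CC2CCCC(C1)B2CC[C@@H]3C(C)=C[C@@H](O[Si](C)(C)C(C)(C)C)[C@@H]4[C@@](C)(CO[Si](C)(C)C(C)(C)C)CCC[C@@]34C | intermediate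
30 | methyl (13E)-6,18-bis(tert-butyldimethylsilyloxy)labda-7,13-dien-15-oate | COC(=O)/C=C(\C)CC[C@@H]1C(C)=C[C@@H](O[Si](C)(C)C(C)(C)C)[C@@H]2[C@@](C)(CO[Si](C)(C)C(C)(C)C)CCC[C@@]12C | intermediate
31 | methyl (4S,5S,6R,9R,10S,13E)-6,18-dihydroxylabda-7,13-dien-15-oate | COC(=O)/C=C(\C)CC[C@@H]1C(C)=C[C@@H](O)[C@@H]2[C@@](C)(CO)CCC[C@@]12C | target

**Step count**
Total: 19 steps. Longest linear sequence: 18 steps (steps 1–16, 18, 19); step 17 is a one-step side branch.

**Steps most likely to fail**

Step 8 (proposed new method). The bridged transition state may be too strained. The ester may not reach its folded cisoid rotamer. The diene may isomerise by [1,5]-hydrogen shift before it cycloadds, or intermolecular addition and polymerisation may take over. Fallback, setting out from 13: the alcohol is silylated (TBSCl, imidazole, DMF) to tert-butyl{[(1S)-1,3-dimethyl-2-vinylcyclohex-2-en-1-yl]methoxy}dimethylsilane F1. F1 is then heated with methyl but-2-ynoate (neat, sealed tube, 150 °C, or under 12 kbar at 60 °C) in an intermolecular Diels–Alder reaction, the known mode of addition of acetylenic esters to 1-vinyl-2,6,6-trimethylcyclohexenes. Without the tether neither the regiochemistry nor the C10 face is controlled, so the wanted isomer has to be separated from its regio- and C10 isomers by chromatography. It is compound 18, where the route is rejoined (steps 7–10 are then not needed).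

Step 11. The base may remove a C17 methyl hydrogen instead of a C7 hydrogen, or the trienolate may be protonated at C9 on the C20 face. Fallback, setting out from 18: the isolated C5=C6 bond is hydroborated first (BH3·THF; H2O2, aq NaOAc) to methyl 6-hydroxy-18-(tert-butyldimethylsilyloxy)-12,13,14,15,16-pentanorlabd-8-en-11-oate F2. Mesylation (MsCl, Et3N) gives the 6-mesylate F3. DBU in toluene at 80 °C eliminates it by the vinylogous E1cB path, in which only loss of a C7 hydrogen is productive, to the 6,8-dienoate F4. mCPBA epoxidises the more electron-rich C6=C7 bond on the face away from C19 and C20 to the 6,7-epoxy-8-enoate F5. SmI2 in THF–MeOH at −78 °C opens this γ,δ-epoxy enoate to a samarium dienolate that can only be the C7=C8–C9 one. Its ring B is chair-like with C20 axial, so protonation at C9 occurs trans to C20 and gives 22, where the route is rejoined. This detour also makes step 12 unnecessary.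

Step 16. The basic ylide may deprotonate C9 of the β,γ-unsaturated aldehyde, which would epimerise C9 or move the 7-ene into conjugation. Fallback, setting out from 25: a Horner–Wadsworth–Emmons reaction with the weakly basic anion of dimethyl (2-oxopropyl)phosphonate (Ba(OH)2, wet THF) gives the (11E)-enone F6. Conjugate reduction with [(Ph3P)CuH]6 gives the 14,15-dinor-13-ketone F7. A second Horner–Wadsworth–Emmons reaction with trimethyl phosphonoacetate (NaH, THF) gives 30 together with its 13Z isomer, which is removed by chromatography. The route is rejoined at 30 (steps 17 and 18 are then not needed).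

**Further compounds**
F1 | step 8 | tert-butyl{[(1S)-1,3-dimethyl-2-vinylcyclohex-2-en-1-yl]methoxy}dimethylsilane | CC(C)(C)[Si](C)(C)OC[C@@]1(C)CCCC(C)=C1C=C
F2 | step 11 | methyl 6-hydroxy-18-(tert-butyldimethylsilyloxy)-12,13,14,15,16-pentanorlabd-8-en-11-oate | COC(=O)C1=C(C)C[C@@H](O)[C@@H]2[C@@](C)(CO[Si](C)(C)C(C)(C)C)CCC[C@@]12C
F3 | step 11 | methyl 6-(methylsulfonyloxy)-18-(tert-butyldimethylsilyloxy)-12,13,14,15,16-pentanorlabd-8-en-11-oate | COC(=O)C1=C(C)C[C@@H](OS(C)(=O)=O)[C@@H]2[C@@](C)(CO[Si](C)(C)C(C)(C)C)CCC[C@@]12C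
F4 | step 11 | methyl 18-(tert-butyldimethylsilyloxy)-12,13,14,15,16-pentanorlabda-6,8-dien-11-oate | COC(=O)C1=C(C)C=C[C@@H]2[C@@](C)(CO[Si](C)(C)C(C)(C)C)CCC[C@@]12C
F5 | step 11 | methyl 6,7-epoxy-18-(tert-butyldimethylsilyloxy)-12,13,14,15,16-pentanorlabd-8-en-11-oate (epoxide trans to C20) | COC(=O)C1=C(C)[C@H]3O[C@H]3[C@@H]2[C@@](C)(CO[Si](C)(C)C(C)(C)C)CCC[C@@]12C
F6 | step 16 | (11E)-6,18-bis(tert-butyldimethylsilyloxy)-14,15-dinorlabda-7,11-dien-13-one | CC(=O)/C=C/[C@@H]1C(C)=C[C@@H](O[Si](C)(C)C(C)(C)C)[C@@H]2[C@@](C)(CO[Si](C)(C)C(C)(C)C)CCC[C@@]12C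
F7 | step 16 | 6,18-bis(tert-butyldimethylsilyloxy)-14,15-dinorlabd-7-en-13-one | CC(=O)CC[C@@H]1C(C)=C[C@@H](O[Si](C)(C)C(C)(C)C)[C@@H]2[C@@](C)(CO[Si](C)(C)C(C)(C)C)CCC[C@@]12C
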